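**Plan**

- Labels: ring A is the methoxy ring; ring B is the phenol ring with C1' (O‑aryl), C2' (OH), C3' (H) and C4', C5', C6' (Br).
- Enabling feature: C6'–C5'–C4'(Br3)–C3'(H) of ring B is the carbon chain C2–C3–C4–C5 of 2,3,4‑tribromothiophene. The vicinal oxygens at C1'/C2' map onto the two carbons of an aryloxyalkyne whose second carbon carries boron in place of OH.
- Retrosynthesis: cut C2'–OH back to C2'–B; then cut C1'–C6' and C2'–C3' together (retro‑[4+2], SO2 put back) to the tribromothiophene dioxide and the aryloxyethynyl boronate; then cut C(sp)–B and trace the alkyne to a formate carbon plus CBr4.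
- Forward: ring A is bought complete as 3,5‑dibromosalicylaldehyde and the O–C≡C–B chain is built on its phenol oxygen. Ring B is the only ring made; it closes in the key step, and its three bromines come from the thiophene, never from electrophilic bromination.
- Stereochemistry: the target has no stereocentre; the bridged cycloadduct is a transient racemate whose two bridgehead centres vanish on loss of SO2.

Key step: step 9

**Route**

Step 1
Reactants: 1 tetrabromothiophene
Product: 3 2,3,4-tribromothiophene, via thienyllithium 2 (not isolated)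
Conditions: n-BuLi (1.0 equiv), Et2O, −78 °C; then H2O
Reagents that add atoms: none
Why: Bromine–lithium exchange on tetrabromothiophene is selective for an α‑bromine, and protonation of 2 leaves the 2,3,4‑tribromo pattern with one free α‑CH.

Step 2
Reactants: 3 2,3,4-tribromothiophene
Product: 5 2,3,4-tribromothiophene 1,1-dioxide, via thiophene S-oxide 4 (not isolated)
Conditions: TFAA, urea·H2O2, CH2Cl2, 0 °C to rt
Reagents that add atoms: urea–hydrogen peroxide, OO.NC(N)=O (source of both sulfone oxygens); trifluoroperacetic acid, O=C(OO)C(F)(F)F (formed from it with TFAA, transfers them)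
Why: Electrophilic S‑oxidation with CF3CO3H, the peracid used for electron‑poor halothiophenes, should pass through S‑oxide 4, which is oxidised further faster than it forms, and the three bromines should slow self‑dimerisation of the sulfone enough for isolation and cold storage.

Step 3
Reactants: 6 3,5-dibromosalicylaldehyde
Product: 7 3,5-dibromo-2-methoxybenzaldehyde
Conditions: MeI, K2CO3, DMF, rt
Reagents that add atoms: iodomethane, CI
Why: Williamson O‑methylation of the acidic phenol installs the ring A methoxy group and turns the aldehyde into a Baeyer–Villiger substrate.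

Step 4
Reactants: 7 3,5-dibromo-2-methoxybenzaldehyde
Product: 9 3,5-dibromo-2-methoxyphenol, via aryl formate 8 (not isolated)
Conditions: mCPBA, CH2Cl2, 0 °C to rt; then MeOH, HCl (cat.), rt
Reagents that add atoms: m-chloroperbenzoic acid, O=C(OO)c1cccc(Cl)c1
Why: Baeyer–Villiger oxidation of an ortho‑alkoxybenzaldehyde goes with aryl migration to formate 8, and methanolysis in the same flask gives the phenol, which, unlike the crude formate, can be purified free of m‑chlorobenzoic acid.

Step 5
Reactants: 9 3,5-dibromo-2-methoxyphenol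
Product: 8 3,5-dibromo-2-methoxyphenyl formate (isolated here)
Conditions: HCO2H/Ac2O (premixed, 55 °C); then 9, NaOAc (cat.), THF, 0 °C to rt
Reagents that add atoms: acetic formic anhydride, CC(=O)OC=O (made from formic acid, OC=O, and acetic anhydride, CC(=O)OC(C)=O)
Why: O‑Formylation with the mixed anhydride transfers the more electrophilic formyl group and, after evaporation of the volatiles, should give acid‑free formate for the ylide step.

Step 6
Reactants: 8 3,5-dibromo-2-methoxyphenyl formate
Product: 10 1,5-dibromo-3-[(2,2-dibromoethenyl)oxy]-2-methoxybenzene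
Conditions: CBr4, PPh3, CH2Cl2, 0 °C to rt
Reagents that add atoms: carbon tetrabromide, BrC(Br)(Br)Br
Why: Ramirez dibromomethylenation (first stage of the Corey–Fuchs sequence) is known for formate esters, the most electrophilic ester carbonyls, and Ph3P=CBr2 should convert this aryl formate through the oxaphosphetane into the 2,2‑dibromovinyl ether.

Step 7
Reactants: 10 1,5-dibromo-3-[(2,2-dibromoethenyl)oxy]-2-methoxybenzene
Product: 11 1,5-dibromo-3-[(bromoethynyl)oxy]-2-methoxybenzene
Conditions: NaN(SiMe3)2 (1.1 equiv), THF, −78 °C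
Reagents that add atoms: none
Why: E2 dehydrobromination of a 1,1‑dibromoalkene to the 1‑bromoalkyne removes the only vinylic hydrogen, which sits on the oxygen‑bearing carbon so that bromide is the only possible leaving group, and the silylamide is too weak to metalate the ring A C–H between the two bromines and cannot exchange bromine.

Step 8
Reactants: 11 1,5-dibromo-3-[(bromoethynyl)oxy]-2-methoxybenzene; 12 2-isopropoxy-4,4,5,5-tetramethyl-1,3,2-dioxaborolane
Product: 15 2-[(3,5-dibromo-2-methoxyphenoxy)ethynyl]-4,4,5,5-tetramethyl-1,3,2-dioxaborolane, via alkynylmagnesium chloride 13 (not isolated), via isopropoxyborate complex 14 (not isolated)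
Conditions: i-PrMgCl·LiCl (1.05 equiv), THF, −78 °C; 12, −78 to −20 °C; Me3SiCl, −78 °C to rt
Reagents that add atoms: none
Why: Bromine–magnesium exchange at the sp carbon should be far faster at −78 °C than at the aryl bromides of ring A, the acetylide 13 adds to borate 12, and Me3SiCl removes isopropoxide from ate complex 14 without the protic acid an ynol ether would not tolerate (alkynylboronate synthesis from an acetylide and an alkoxyborolane).

Step 9
Reactants: 5 2,3,4-tribromothiophene 1,1-dioxide; 15 2-[(3,5-dibromo-2-methoxyphenoxy)ethynyl]-4,4,5,5-tetramethyl-1,3,2-dioxaborolane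
Product: 17 2-[3,4,5-tribromo-2-(3,5-dibromo-2-methoxyphenoxy)phenyl]-4,4,5,5-tetramethyl-1,3,2-dioxaborolane, via sulfone-bridged cycloadduct 16 (not isolated)
Conditions: PhMe, 90 °C; 5 (1.5 equiv) added slowly; Ar sweep
Reagents that add atoms: none
Why: Proposed new method: an inverse‑electron‑demand [4+2] cycloaddition of the electron‑poor diene of 5 (C2=C3–C4=C5) with the push–pull alkyne 15 should give the 7‑thiabicyclo[2.2.1]heptadiene 7,7‑dioxide 16, which loses SO2 by cheletropic extrusion to give the arene; the closest known reactions are the Diels–Alder/SO2‑extrusion benzannulations of halogenated thiophene 1,1‑dioxides with alkynes and the cycloaddition–extrusion benzannulations of alkynylboronates with cyclopentadienones and 2‑pyrones. Ring B closes by intermolecular [4+2] formation of the C1'–C6' and C2'–C3' bonds followed by aromatisation through loss of the one‑atom sulfur bridge, with no elimination step that could expel the aryloxy group. The two bridgehead stereocentres of 16 are tied to each other by the bicycle, form as a racemate and disappear on aromatisation. The step needs one regiochemistry: the boron‑bearing carbon, which is the nucleophilic β‑carbon of the ynol ether, must bond to the unsubstituted C5 of the dioxide, where attack is least hindered and places the developing negative charge on the bromine‑bearing C2/C4 termini next to the sulfone, so that the oxygen‑bearing carbon joins C2 and ends beside C6'–Br. It also needs the cross‑cycloaddition to outrun [4+2] dimerisation of 5, for which slow addition keeps the dioxide concentration low, and a dry, argon‑swept medium so that SO2 and moisture do not protodeborylate 15.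

Step 10
Reactants: 17 2-[3,4,5-tribromo-2-(3,5-dibromo-2-methoxyphenoxy)phenyl]-4,4,5,5-tetramethyl-1,3,2-dioxaborolane
Product: 19 3,4,5-tribromo-2-(3,5-dibromo-2-methoxyphenoxy)phenol, via aryl pinacol borate 18 (not isolated)
Conditions: 30% aq. H2O2, THF/pH 7 phosphate buffer, 0 °C to rt
Reagents that add atoms: hydrogen peroxide, OO
Why: Oxidation of the C–B bond by hydroperoxide (1,2‑shift of the aryl group from boron to oxygen, then hydrolysis of borate 18) should replace boron by hydroxyl at C2' under buffered conditions that leave the rest of the molecule alone.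

**Compound list**

1 | tetrabromothiophene | Brc1sc(Br)c(Br)c1Br | starting material
2 | 3,4,5-tribromothiophen-2-yllithium | [Li]c1sc(Br)c(Br)c1Br | intermediate
3 | 2,3,4-tribromothiophene | Brc1csc(Br)c1Br | intermediate
4 | 2,3,4-tribromothiophene 1-oxide (racemic at sulfur) | O=S1C=C(Br)C(Br)=C1Br | intermediate
5 | 2,3,4-tribromothiophene 1,1-dioxide | O=S1(=O)C=C(Br)C(Br)=C1Br | intermediate
6 | 3,5-dibromosalicylaldehyde (3,5-dibromo-2-hydroxybenzaldehyde) | O=Cc1cc(Br)cc(Br)c1O | starting material
7 | 3,5-dibromo-2-methoxybenzaldehyde | COc1c(Br)cc(Br)cc1C=O | intermediate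
8 | 3,5-dibromo-2-methoxyphenyl formate | COc1c(Br)cc(Br)cc1OC=O | intermediate
9 | 3,5-dibromo-2-methoxyphenol | COc1c(Br)cc(Br)cc1O | intermediate
10 | 1,5-dibromo-3-[(2,2-dibromoethenyl)oxy]-2-methoxybenzene | COc1c(Br)cc(Br)cc1OC=C(Br)Br | intermediate
11 | 1,5-dibromo-3-[(bromoethynyl)oxy]-2-methoxybenzene | COc1c(Br)cc(Br)cc1OC#CBr | intermediate
12 | 2-isopropoxy-4,4,5,5-tetramethyl-1,3,2-dioxaborolane | CC(C)OB1OC(C)(C)C(C)(C)O1 | starting material
13 | [(3,5-dibromo-2-methoxyphenoxy)ethynyl]magnesium chloride | COc1c(Br)cc(Br)cc1OC#C[Mg]Cl | intermediate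
14 | chloromagnesium [(3,5-dibromo-2-methoxyphenoxy)ethynyl](isopropoxy)(pinacolato)borate | COc1c(Br)cc(Br)cc1OC#C[B-]1(OC(C)C)OC(C)(C)C(C)(C)O1.[Mg+]Cl | intermediate
15 | 2-[(3,5-dibromo-2-methoxyphenoxy)ethynyl]-4,4,5,5-tetramethyl-1,3,2-dioxaborolane | COc1c(Br)cc(Br)cc1OC#CB1OC(C)(C)C(C)(C)O1 | intermediate
16 | 1,5,6-tribromo-2-(3,5-dibromo-2-methoxyphenoxy)-3-(4,4,5,5-tetramethyl-1,3,2-dioxaborolan-2-yl)-7-thiabicyclo[2.2.1]hepta-2,5-diene 7,7-dioxide (racemic; one enantiomer drawn) | O=S1(=O)[C@@]2(Br)C(Br)=C(Br)[C@@H]1C(B3OC(C)(C)C(C)(C)O3)=C2Oc4cc(Br)cc(Br)c4OC | intermediate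
17 | 2-[3,4,5-tribromo-2-(3,5-dibromo-2-methoxyphenoxy)phenyl]-4,4,5,5-tetramethyl-1,3,2-dioxaborolane | COc1c(Br)cc(Br)cc1Oc1c(B2OC(C)(C)C(C)(C)O2)cc(Br)c(Br)c1Br | intermediate
18 | 2-[3,4,5-tribromo-2-(3,5-dibromo-2-methoxyphenoxy)phenoxy]-4,4,5,5-tetramethyl-1,3,2-dioxaborolane | COc1c(Br)cc(Br)cc1Oc1c(OB2OC(C)(C)C(C)(C)O2)cc(Br)c(Br)c1Br | intermediate
19 | 3,4,5-tribromo-2-(3,5-dibromo-2-methoxyphenoxy)phenol | COc1c(Br)cc(Br)cc1Oc1c(O)cc(Br)c(Br)c1Br | target

**Step count**

Total: 10 steps. Longest linear sequence: 8 steps (6 to 19 through steps 3–10); the thiophene branch (steps 1–2) joins at step 9.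

**Three steps most likely to fail**

1. Step 9 (the step labelled as a new method). What may go wrong: the cycloaddition may be slower than self‑dimerisation of the dioxide; a stepwise zwitterionic addition may divert to [2+2] products; the regiochemistry may erode; the alkynyl C–B bond may be lost before cycloaddition. The fallback uses known chemistry only, sets out from phenol 9 and returns at target 19. Commercial 3‑fluoro‑4‑nitroaniline is brominated at both positions ortho to nitrogen (NBS, MeCN) to 2,6-dibromo-3-fluoro-4-nitroaniline F1. This is diazotised (NaNO2, H2SO4/AcOH) to 2,6-dibromo-3-fluoro-4-nitrobenzenediazonium hydrogensulfate F2 and converted by a Sandmeyer reaction (CuBr, HBr) into 1,2,3-tribromo-4-fluoro-5-nitrobenzene F3. Phenol 9 displaces the fluoride ortho to the nitro group (SNAr; K2CO3, DMF) to give 1,5-dibromo-2-methoxy-3-(2,3,4-tribromo-6-nitrophenoxy)benzene F4. Reduction with Fe/NH4Cl (EtOH/H2O) should give 3,4,5-tribromo-2-(3,5-dibromo-2-methoxyphenoxy)aniline F5. Diazotisation (NaNO2, aq. H2SO4, 0 °C) gives 3,4,5-tribromo-2-(3,5-dibromo-2-methoxyphenoxy)benzenediazonium hydrogensulfate F6, and hydroxydediazoniation with Cu2O in concentrated aqueous Cu(NO3)2, where the high copper concentration should outpace Pschorr cyclisation onto ring A, gives 19.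

2. Step 8. What may go wrong: bromine–magnesium exchange may also occur at the ring A bromine ortho to the methoxy group; the Grignard reagent may add to the ynol ether; the alkynylboronate may lose boron during isolation. The fallback sets out from dibromovinyl ether 10 and returns at alkynylmagnesium chloride 13. Pd(PPh3)4‑catalysed hydrogenolysis with Bu3SnH removes the bromine trans to the aryloxy group and should give 1,5-dibromo-3-{[(Z)-2-bromoethenyl]oxy}-2-methoxybenzene F7. Anti‑elimination of HBr with NaN(SiMe3)2 (THF, −78 to 0 °C) gives the terminal ynol ether 1,5-dibromo-3-(ethynyloxy)-2-methoxybenzene F8. Its acidic C–H is removed by i‑PrMgCl without LiCl (THF, 0 °C), an acid–base reaction that needs no halogen–metal exchange, to give 13, which is borylated and released as in step 8 and used without storage.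

3. Step 6. What may go wrong: the adduct of the ylide with the aryl formate may collapse by expelling the aryloxide (formyl transfer to the ylide) instead of by olefination, since the phenoxide is a good leaving group. The fallback sets out from phenol 9 and returns at bromoalkyne 11. Phenol 9 adds to commercial tribromoethylene under K2CO3 in DMF (elimination–addition, the bromine counterpart of the trichloroethylene route to aryl 1,2‑dichlorovinyl ethers) to give 1,5-dibromo-3-{[(E)-1,2-dibromoethenyl]oxy}-2-methoxybenzene F9. Dehydrobromination with NaN(SiMe3)2 (THF, −78 °C) gives 11, so no carbonyl olefination is needed.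

**Further compounds**

F1 | step 9 | 2,6-dibromo-3-fluoro-4-nitroaniline | Nc1c(Br)cc([N+](=O)[O-])c(F)c1Br
F2 | step 9 | 2,6-dibromo-3-fluoro-4-nitrobenzenediazonium hydrogensulfate | N#[N+]c1c(Br)cc([N+](=O)[O-])c(F)c1Br.OS(=O)(=O)[O-]
F3 | step 9 | 1,2,3-tribromo-4-fluoro-5-nitrobenzene | O=[N+]([O-])c1cc(Br)c(Br)c(Br)c1F
F4 | step 9 | 1,5-dibromo-2-methoxy-3-(2,3,4-tribromo-6-nitrophenoxy)benzene | COc1c(Br)cc(Br)cc1Oc1c([N+](=O)[O-])cc(Br)c(Br)c1Br
F5 | step 9 | 3,4,5-tribromo-2-(3,5-dibromo-2-methoxyphenoxy)aniline | COc1c(Br)cc(Br)cc1Oc1c(N)cc(Br)c(Br)c1Br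
F6 | step 9 | 3,4,5-tribromo-2-(3,5-dibromo-2-methoxyphenoxy)benzenediazonium hydrogensulfate | COc1c(Br)cc(Br)cc1Oc1c([N+]#N)cc(Br)c(Br)c1Br.OS(=O)(=O)[O-]
F7 | step 8 | 1,5-dibromo-3-{[(Z)-2-bromoethenyl]oxy}-2-methoxybenzene | COc1c(Br)cc(Br)cc1O/C=C\Br
F8 | step 8 | 1,5-dibromo-3-(ethynyloxy)-2-methoxybenzene | COc1c(Br)cc(Br)cc1OC#C
F9 | step 6 | 1,5-dibromo-3-{[(E)-1,2-dibromoethenyl]oxy}-2-methoxybenzene | COc1c(Br)cc(Br)cc1O/C(Br)=C\Br
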